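## Structural features

The target is a monocyclic bisabolane-type sesquiterpenoid. One cyclohexane ring (locants C1, C2, C3, C4 carrying Br and methyl, C5 carrying Cl, C6) is joined through its quaternary carbinol carbon C1 to a 4-hydroxy-6-methylhepta-1,5-dien-2-yl chain: C7 with the exocyclic methylene, C8, the secondary carbinol C9 and the C10=C11 isopropylidene end. The ring holds three stereocentres, C1 (R), C4 (S) and C5 (S). C4 and C5 are adjacent, the halogens are trans, bromine is cis to the C1 hydroxyl and chlorine is cis to C7. In the chair with the side chain equatorial both halogens are equatorial, while the C4 methyl and the C1 hydroxyl are axial. The fourth stereocentre, C9 (S), lies on the flexible chain, 1,4 to C1 through the sp2 carbon C7, so the ring cannot be expected to control it. Fragile groups are the tertiary bromide (ionisation, loss of HBr, halide exchange under Lewis acids), the tertiary allylic alcohol at C1, the acid-labile allylic C9 alcohol, and the 1,1-disubstituted alkene, which can slip into conjugation once C9 is a ketone. The real difficulty is halogen regiochemistry tied to configuration: a bromonium ion on a C4=C5 alkene opened by chloride gives the tertiary chloride and secondary bromide, the reverse of what is needed, and the pair must also be placed correctly relative to C1 across the ring. The key step exploits the antiperiplanar C4–Cl/C5–Br pair on ring carbons C4 and C5 of that kinetic adduct: the halogens change places, each on its own ring face, so the face fixed for bromine by the C1 carboxyl carbon (C7) becomes the C4 (Br) and C5 (Cl) configuration of the target.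

## Logic of the disconnections

15 to 14: the C9–H bond is cut, taking the carbinol back to a ketone. C9 is remote from the ring stereocentres, so it is best set by a reagent-controlled reduction. This removes one stereocentre. The forward step must tell the CH2 arm from the alkenyl arm, reduce 1,2 only, and leave halides and alkenes alone.

14 to 12 + 13: the C8–C9 bond is cut. A β,γ-unsaturated ketone with the alkene as an exocyclic methylene is the direct retron of an allylsilane acylation, which places the C7 methylene without a separate olefination. The five-carbon chain end arrives in one piece from 13. The forward step needs a Lewis acid at low temperature that spares the tertiary bromide and the C1 alcohol and does not move the alkene.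

12 to 10 (through 11): the two C7–CH2 bonds are cut back to the ester carbonyl. C7 is already present as the carboxyl carbon that was used for face control, so no carbon is wasted. The C1 benzoate is removed in the same operation. The nucleophile must be of low basicity because of the tertiary bromide.

10 to 9 (key): the C4–Br and C5–Cl bonds are cut and re-formed as C4–Cl and C5–Br. The halogen pattern of 10 cannot be made by opening a bromonium ion, whereas that of 9 is the normal kinetic outcome. The gain is that a regiochemical problem becomes a known addition. The demand is that the equilibrium between 9 and 10 can be brought far enough to 10 and that the shift stays stereospecific.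

9 to 8 to 7 to 6: C4–Cl is traced to C4–O, then the lactone C4–O bond and the C5–Br bond are cut. The carboxyl group on C1 can only reach one face, so it decides the face of the bromonium ion. Three stereocentres are reduced to one. The forward steps need anti addition, lactone opening without epoxide formation, and replacement of C4–O by C4–Cl with retention.

6 to 5 to 3 + 4: after adjusting the oxidation level at C7, the ring bonds C1–C6 and C2–C3 are cut. A cyclohexene with an oxygenated quaternary C1 and a 1,4-related methyl is the retron of a [4+2] cycloaddition. Two achiral, acyclic partners result. The forward step must give the 1,4 ("para") regiochemistry and select one face of 3.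

3 to 2 to 1: the enol C–O acyl bond and the two acetal C–O bonds are cut. 3 polymerises on storage and is therefore released from the stable 2 just before use. The demand is O- rather than C-acylation of 1.

## Other disconnections considered

Alternative 1: The cut is the C1–O bond of the ring (with a temporary C2–O bond).
- Route: the C1 carbinol is traced to the allylic C1=C2 alkene of (4-methylcyclohexa-1,4-dien-1-yl)methanol A2, which would come from 4 and methyl propiolate A1 by cycloaddition and reduction of the ester group.
- Forward key step: Ti(OiPr)4, D-(−)-diethyl tartrate and t-BuOOH would epoxidise only the allylic alkene, giving [(1R,6R)-4-methyl-7-oxabicyclo[4.1.0]hept-3-en-1-yl]methanol A3. Hydride opening at the less hindered C2 would give (R)-1-(hydroxymethyl)-4-methylcyclohex-3-en-1-ol A4, and oxidation of the primary alcohol would reach the hydroxy acid level of the chosen route.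
- In its favour: the facial rule for this class of 2,3-disubstituted allylic alcohol is dependable, the homoallylic C4=C5 alkene is left for the halogens, and the reagents are cheap. On the reliability of the C1 configuration it is the better of the two plans.
- Against it here: it solves C1 only. The cycloaddition with A1 has a para/meta problem and gives a 1,4-diene that aromatises easily. C7 arrives at the alcohol level, so a reduction, an epoxide opening and a two-stage oxidation replace one aldehyde oxidation, about two steps more.
- Comparison: both plans deliver the same cyclohexene with the oxygenated quaternary C1. Face selection comes from a titanium tartrate template instead of a shielded iminium ion. The chosen route is ahead in step economy. Since the halogen problem is untouched, this disconnection could only replace steps 1 to 4, not the halogen interchange.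

Alternative 2: The cut is the pair of ring bonds C2–C3 and C1–C6.
- Forward key step: 4 and 3 would combine under a chiral primary ammonium salt (or a proline-derived oxazaborolidinium triflimide) to give (R)-1-formyl-4-methylcyclohex-3-en-1-yl benzoate A5, which is compound 5 of the chosen route.
- In its favour: one catalytic step builds the ring and the C1 stereocentre and brings C7 in at a useful oxidation level. No shorter entry is apparent.
- Against it as the strategic centre: it says nothing about C4 and C5. Direct bromochlorination of A5 or its derivatives would put chloride on the tertiary carbon, with little face control from C1.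
- Comparison: on C1 it is the equal of the chosen plan by definition, because the chosen plan uses it as step 3. It forms two C–C bonds and a ring, which the halogen interchange does not. Mechanistically it is a concerted cycloaddition set against an ion-pair shift. In step count nothing is gained or lost. The difference is only where the strategic weight is placed, and the harder problem of the target lies at C4/C5.

Alternative 3: The cut is the C5–Cl bond together with a temporary C4–O bond.
- Forward key step: N-chlorosuccinimide or t-BuOCl would add electrophilic chlorine to the C4=C5 alkene of methyl (R)-1-hydroxy-4-methylcyclohex-3-ene-1-carboxylate A6 while the C1 oxygen closes onto C4. The product would be methyl (1R,3S,4S)-3-chloro-4-methyl-7-oxabicyclo[2.2.1]heptane-1-carboxylate A7, with chlorine anti to the oxygen bridge. The C4–O bond would then be exchanged for C4–Br.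
- In its favour: the regiochemistry is kinetic and secure, because the internal oxygen takes the tertiary position and chlorine is left on C5, cis to C7. No equilibrium is involved. On regiochemical certainty it is the better plan.
- Against it here: the transannular closure needs a boat and gives a strained bicycle, and it must compete with ene-type allylic chlorination of the trisubstituted alkene. The later C4–O to C4–Br exchange must go with retention at a tertiary centre. That relies on chlorine bridging, which is weaker than bromine bridging, or on ion-pair return; an open cation would give the cis-bromochloride and alkenes. The exchange also needs a strong acid in the presence of the ester.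
- Comparison: the step count is the same. The chosen plan has intrinsic stereospecificity (two suprafacial shifts) but an uncertain position of equilibrium. This alternative has intrinsic regiochemistry but uncertain stereochemical fidelity at C4. The two are complementary, and this one is kept as the fallback for the key step.

Key step: step 8

Remark on the chemistry (assumption): the (R)-diamine salt in step 3 is taken to give the (R)-adduct; the sense is to be confirmed on 5, and the antipodal diamine is used if it proves opposite.

Remark on the chemistry (assumption): bromolactonisation is written as the Markovnikov δ-lactone 7. The regioisomeric γ-lactone (oxygen on C5, bromine on C4) would carry bromine on the same face and would ionise in step 7 to the same bromonium ion, so it would lead to 9 or directly to 10.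

Remark on the chemistry: 9 and 10 carry the C1 oxygen as the benzoate inherited from step 3 instead of a free hydroxyl. Skeleton, halogens and descriptors are those of the parent hydroxy esters: (1R,3R,4R) for 9 and, after inversion at both C4 and C5, (1R,3S,4S) for 10.

## Route

Step 1
Reactants: 1 2,2-dimethyl-1,3-dioxan-5-one
Product: 2 2,2-dimethyl-4H-1,3-dioxin-5-yl benzoate
Conditions: BzCl, Et3N, 4-(dimethylamino)pyridine (cat.), CH2Cl2, 0 °C to rt
Reagents that add atoms: benzoyl chloride, O=C(Cl)c1ccccc1
Why: The ketone between two alkoxymethylene groups enolises readily under amine base and the enol is O-benzoylated (enol ester formation), giving a storable precursor of the dienophile.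

Step 2
Reactants: 2 2,2-dimethyl-4H-1,3-dioxin-5-yl benzoate
Product: 3 2-(benzoyloxy)acrolein (3-oxoprop-1-en-2-yl benzoate)
Conditions: PhMe, 110 °C, N2, acetone distilled off; used crude
Reagents that add atoms: none
Why: Retro-hetero-Diels–Alder cycloreversion of the 4H-1,3-dioxin expels acetone and unveils the α-acyloxy enal, which is used at once because it polymerises.

Step 3
Reactants: 3 2-(benzoyloxy)acrolein; 4 isoprene
Product: 5 (R)-1-formyl-4-methylcyclohex-3-en-1-yl benzoate
Conditions: (R)-1,1'-binaphthyl-2,2'-diamine (5 mol %), Tf2NH (9.5 mol %), EtCN, −75 °C
Reagents that add atoms: none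
Why: Iminium-catalysed asymmetric Diels–Alder reaction: the primary ammonium salt condenses with the enal, the acyloxy group fixes the iminium geometry by hydrogen bonding, and the binaphthyl screens one face, so the catalyst sets C1; the larger diene coefficient at C1 of isoprene meets the β-carbon, giving the 1,4 ("para") adduct.

Step 4
Reactants: 5 (R)-1-formyl-4-methylcyclohex-3-en-1-yl benzoate
Product: 6 (R)-1-(benzoyloxy)-4-methylcyclohex-3-ene-1-carboxylic acid
Conditions: NaClO2, NaH2PO4, 2-methylbut-2-ene (10 equiv), t-BuOH/H2O, 0 °C to rt
Reagents that add atoms: NaClO2, [Na+].[O-]Cl=O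
Why: Pinnick oxidation converts the hindered, non-enolisable aldehyde to the acid without touching the benzoate, and the scavenger alkene in excess takes up HOCl before it can add to the ring alkene.

Step 5
Reactants: 6 (R)-1-(benzoyloxy)-4-methylcyclohex-3-ene-1-carboxylic acid
Product: 7 (1R,4R,6R)-6-bromo-1-methyl-3-oxo-2-oxabicyclo[2.2.2]octan-4-yl benzoate (δ-lactone; lactone oxygen on C4 on the same ring face as C7, bromine on C5 on the opposite face)
Conditions: NBS, NaHCO3 (0.2 equiv), DMF, 0 °C, dark
Reagents that add atoms: N-bromosuccinimide, O=C1CCC(=O)N1Br
Why: Bromolactonisation: the carboxyl group can close only on its own face of the ring, so the bromonium ion consumed is the one on the opposite face; Markovnikov attack at the tertiary C4 through a boat and anti addition set C4–O syn and C5–Br anti to C7, both under control of C1.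

Step 6
Reactants: 7 (1R,4R,6R)-6-bromo-1-methyl-3-oxo-2-oxabicyclo[2.2.2]octan-4-yl benzoate
Product: 8 methyl (1R,3R,4R)-1-(benzoyloxy)-3-bromo-4-hydroxy-4-methylcyclohexane-1-carboxylate
Conditions: (+)-camphor-10-sulfonic acid (10 mol %), MeOH, 40 °C; solid NaHCO3 before concentration
Reagents that add atoms: methanol, CO
Why: Acid-catalysed transesterification opens the strained boat lactone at the acyl–oxygen bond, so C4 and C5 keep their configuration; acid is used instead of methoxide because an alkoxide at C4 would close the trans-bromohydrin to an epoxide.

Step 7
Reactants: 8 methyl (1R,3R,4R)-1-(benzoyloxy)-3-bromo-4-hydroxy-4-methylcyclohexane-1-carboxylate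
Product: 9 methyl (1R,3R,4R)-1-(benzoyloxy)-3-bromo-4-chloro-4-methylcyclohexane-1-carboxylate
Conditions: SOCl2 (1.5 equiv), CH2Cl2, 0 °C to rt, no base
Reagents that add atoms: thionyl chloride, O=S(Cl)Cl
Why: The chlorosulfite of the tertiary alcohol ionises with anchimeric help from the antiperiplanar C5 bromine, and chloride opens the resulting bromonium ion at the tertiary carbon from the face the oxygen left (neighbouring-group participation, trans-diaxial Markovnikov opening), so C4–Cl replaces C4–O with net retention.

Step 8
Reactants: 9 methyl (1R,3R,4R)-1-(benzoyloxy)-3-bromo-4-chloro-4-methylcyclohexane-1-carboxylate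
Product: 10 methyl (1R,3S,4S)-1-(benzoyloxy)-4-bromo-3-chloro-4-methylcyclohexane-1-carboxylate
Conditions: MeCN (0.05 M), 2,6-di-tert-butylpyridine (5 mol %), 75 °C, dark, to equilibrium; chromatography, recovered 9 resubjected
Reagents that add atoms: none
Why: Thermal 1,2-dyotropic interchange of a trans-diaxial vicinal dihalide, the reaction type known as the diaxial-to-diequatorial rearrangement of 5α,6β-dihalo steroids and 1,2-dihalocyclohexanes. In the chair of 9 with C4–Cl and C5–Br antiperiplanar, the C5 bromine bridges to C4 on its face while chloride leaves the tertiary carbon and crosses the other face to C5, through a tight bromonium–chloride ion pair or four-centre transition state; no ring is closed and no C–C bond changes. Because each halogen stays on its own face, both carbons are inverted: the new C4–Br (S) and C5–Cl (S) centres are fixed by the face that bromine took in step 5, and C1 is not involved. The selectivity needed is thermodynamic, since the shift is reversible: 10 gains two equatorial halogens and loses the 1,3-diaxial contact between C5–Br and the axial C1 oxygen of 9, but pays with an axial C4 methyl and with bromine instead of chlorine on the tertiary carbon. These terms are of comparable size, so conversion may stop at a mixture. The C1 benzoate (no O–H···Br hydrogen bond, a more demanding axial group facing C5–Br than OH, a smaller equatorial preference than the ester) and the polar solvent, which stabilises the gauche diequatorial dihalide over the diaxial chair of 9, are chosen to shift it towards 10. The benzoate also removes the free C1 hydroxyl, which could close onto C4 across the ring once the tertiary halide ionises. No external halide is present, so scrambling to dibromide or dichloride is excluded, and the hindered base takes up traces of HX that would start elimination.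

Step 9
Reactants: 10 methyl (1R,3S,4S)-1-(benzoyloxy)-4-bromo-3-chloro-4-methylcyclohexane-1-carboxylate
Product: 12 (1R,3S,4S)-4-bromo-3-chloro-4-methyl-1-[3-(trimethylsilyl)prop-1-en-2-yl]cyclohexan-1-ol, via bis(silylmethyl) diol 11 (not isolated)
Conditions: Me3SiCH2MgCl (6 equiv), CeCl3 (6 equiv), THF, −78 °C to rt; sat. aq. NH4Cl; crude 11, SiO2, CH2Cl2, rt
Reagents that add atoms: (trimethylsilyl)methylmagnesium chloride, C[Si](C)(C)C[Mg]Cl
Why: The weakly basic organocerium reagent adds twice to the methyl ester and cleaves the benzoate by the same double addition without eliminating the tertiary bromide; the β-hydroxysilane 11 then loses Me3SiOH on silica (acid-type Peterson elimination) to give the 2-substituted allylsilane, and no stereocentre is formed or touched.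

Step 10
Reactants: 12 (1R,3S,4S)-4-bromo-3-chloro-4-methyl-1-[3-(trimethylsilyl)prop-1-en-2-yl]cyclohexan-1-ol; 13 3-methylbut-2-enoyl chloride
Product: 14 2-[(1R,3S,4S)-4-bromo-3-chloro-1-hydroxy-4-methylcyclohexyl]-6-methylhepta-1,5-dien-4-one
Conditions: 13 (1.3 equiv), TiCl4 (2.2 equiv), 2,6-di-tert-butyl-4-methylpyridine (1.2 equiv), CH2Cl2, −78 °C, 15 min; sat. aq. NaHCO3 at −78 °C; used directly
Reagents that add atoms: none
Why: Lewis-acid-promoted acylation of an allylsilane (Hosomi–Sakurai type, SE2'): the activated acyl chloride attacks the terminal CH2, the β-silyl cation loses Me3SiCl and the alkene is re-formed as the C7 methylene, a reaction type established for 2-substituted allylsilanes and α,β-unsaturated acid chlorides; the hindered base takes up HCl released when the C1 hydroxyl binds titanium, which suppresses protodesilylation and alkene migration.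

Step 11
Reactants: 14 2-[(1R,3S,4S)-4-bromo-3-chloro-1-hydroxy-4-methylcyclohexyl]-6-methylhepta-1,5-dien-4-one
Product: 15 (1R,3S,4S)-4-bromo-3-chloro-1-[(4S)-4-hydroxy-6-methylhepta-1,5-dien-2-yl]-4-methylcyclohexan-1-ol
Conditions: (R)-1-methyl-3,3-diphenyltetrahydro-1H,3H-pyrrolo[1,2-c][1,3,2]oxazaborole ((R)-Me-CBS, 20 mol %), catecholborane (2.5 equiv), PhMe, −78 °C; MeOH, then aq. NaHCO3
Reagents that add atoms: none
Why: Corey–Bakshi–Shibata reduction: the ketone binds the catalyst boron anti to its larger arm, taken to be the alkenyl group as in other enones, and hydride is delivered within the complex to one face, which with the (R)-catalyst should give the (S)-carbinol at C9 under reagent control; catecholborane at −78 °C leaves alkenes and halides alone.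

## Compound list

1 | 2,2-dimethyl-1,3-dioxan-5-one | CC1(C)OCC(=O)CO1 | starting material
2 | 2,2-dimethyl-4H-1,3-dioxin-5-yl benzoate | CC1(C)OCC(OC(=O)c2ccccc2)=CO1 | intermediate
3 | 2-(benzoyloxy)acrolein (3-oxoprop-1-en-2-yl benzoate) | C=C(C=O)OC(=O)c1ccccc1 | intermediate
4 | isoprene | C=CC(C)=C | starting material
5 | (R)-1-formyl-4-methylcyclohex-3-en-1-yl benzoate | O=C[C@@]1(OC(=O)c2ccccc2)CCC(C)=CC1 | intermediate
6 | (R)-1-(benzoyloxy)-4-methylcyclohex-3-ene-1-carboxylic acid | OC(=O)[C@@]1(OC(=O)c2ccccc2)CCC(C)=CC1 | intermediate
7 | (1R,4R,6R)-6-bromo-1-methyl-3-oxo-2-oxabicyclo[2.2.2]octan-4-yl benzoate | O=C1O[C@]2(C)CC[C@@]1(OC(=O)c3ccccc3)C[C@H]2Br | intermediate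
8 | methyl (1R,3R,4R)-1-(benzoyloxy)-3-bromo-4-hydroxy-4-methylcyclohexane-1-carboxylate | COC(=O)[C@@]1(OC(=O)c2ccccc2)CC[C@@](C)(O)[C@H](Br)C1 | intermediate
9 | methyl (1R,3R,4R)-1-(benzoyloxy)-3-bromo-4-chloro-4-methylcyclohexane-1-carboxylate | COC(=O)[C@@]1(OC(=O)c2ccccc2)CC[C@@](C)(Cl)[C@H](Br)C1 | intermediate
10 | methyl (1R,3S,4S)-1-(benzoyloxy)-4-bromo-3-chloro-4-methylcyclohexane-1-carboxylate | COC(=O)[C@@]1(OC(=O)c2ccccc2)CC[C@](C)(Br)[C@@H](Cl)C1 | intermediate
11 | (1R,3S,4S)-4-bromo-3-chloro-1-[2-hydroxy-1,3-bis(trimethylsilyl)propan-2-yl]-4-methylcyclohexan-1-ol | C[Si](C)(C)CC(O)(C[Si](C)(C)C)[C@@]1(O)CC[C@](C)(Br)[C@@H](Cl)C1 | intermediate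
12 | (1R,3S,4S)-4-bromo-3-chloro-4-methyl-1-[3-(trimethylsilyl)prop-1-en-2-yl]cyclohexan-1-ol | C=C(C[Si](C)(C)C)[C@@]1(O)CC[C@](C)(Br)[C@@H](Cl)C1 | intermediate
13 | 3-methylbut-2-enoyl chloride | CC(C)=CC(Cl)=O | starting material
14 | 2-[(1R,3S,4S)-4-bromo-3-chloro-1-hydroxy-4-methylcyclohexyl]-6-methylhepta-1,5-dien-4-one | C=C(CC(=O)C=C(C)C)[C@@]1(O)CC[C@](C)(Br)[C@@H](Cl)C1 | intermediate
15 | (1R,3S,4S)-4-bromo-3-chloro-1-[(4S)-4-hydroxy-6-methylhepta-1,5-dien-2-yl]-4-methylcyclohexan-1-ol | C=C(C[C@H](O)C=C(C)C)[C@@]1(O)CC[C@](C)(Br)[C@@H](Cl)C1 | target

## Step count and least certain steps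

Total step count: 11. Longest linear sequence: 11 steps (1 to 15); 4 and 13 enter at steps 3 and 10.

Step 8 (key step). The most likely failure is incomplete or unfavourable equilibration. The relief of the Br/O 1,3-diaxial contact and the gain of two equatorial halogens are offset by an axial methyl group and by the weaker preference of bromine for the tertiary carbon, and ionisation can also leak into loss of HX. The fallback sets out from 6 and comes back at 12; it installs the halogens in the opposite order, so no equilibrium is needed. Saponification of 6 (LiOH, THF/H2O) would give (R)-1-hydroxy-4-methylcyclohex-3-ene-1-carboxylic acid F1. Esterification with (trimethylsilyl)diazomethane in PhMe/MeOH would give methyl (R)-1-hydroxy-4-methylcyclohex-3-ene-1-carboxylate F2 (the same compound as A6). N-Chlorosuccinimide in CH2Cl2 at 0 °C should close the C1 oxygen onto C4 while chlorine adds to C5 on the opposite face, giving methyl (1R,3S,4S)-3-chloro-4-methyl-7-oxabicyclo[2.2.1]heptane-1-carboxylate F3 (the same compound as A7). Cleavage of the tertiary C4–O bond with BBr3 (CH2Cl2, −78 °C), with the C5 chlorine bridging the developing cation so that bromide enters on the face the oxygen left, should give methyl (1R,3S,4S)-4-bromo-3-chloro-1-hydroxy-4-methylcyclohexane-1-carboxylate F4. F4 is taken through the conditions of step 9, with four equivalents of the reagent, to 12.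

Step 10. TiCl4 may ionise the tertiary bromide or the tertiary allylic alcohol at C1, and the allylsilane may be protodesilylated. The C7 alkene may also drift into conjugation, or the C1 hydroxyl may close onto the new C9 carbonyl as a hemiketal that dehydrates. The fallback sets out from 12 and comes back at 15, bypassing 14 and step 11. It is a catalytic enantioselective Hosomi–Sakurai addition of 12 to 3-methylbut-2-enal in EtCN at −78 °C. The catalyst is a chiral (acyloxy)borane prepared from a 2-O-(2,6-diisopropoxybenzoyl)tartaric acid (antipode selected for 9S) and 3,5-bis(trifluoromethyl)phenylboronic acid. It forms C8–C9 and the C9 stereocentre together without a stoichiometric strong Lewis acid. The primary product, (1R,3S,4S)-4-bromo-3-chloro-4-methyl-1-{(4S)-6-methyl-4-[(trimethylsilyl)oxy]hepta-1,5-dien-2-yl}cyclohexan-1-ol F5, is desilylated with citric acid in MeOH to 15.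

Step 11. Facial selectivity may be poor if the catalyst does not clearly rank the 2-methylprop-1-enyl arm above the CH2 arm, which is unbranched at the carbonyl but bulky further out. Some conjugate reduction is also possible. The fallback sets out from 14 and comes back at 15. It gives up reagent control: Luche reduction (NaBH4, CeCl3·7H2O, MeOH, −40 °C), separation of the two C9 epimers by chromatography (they are diastereomers), and return of the unwanted (1R,3S,4S)-4-bromo-3-chloro-1-[(4R)-4-hydroxy-6-methylhepta-1,5-dien-2-yl]-4-methylcyclohexan-1-ol F6 to 14 by oxidation with MnO2 in CH2Cl2.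

Step 3. Enantiofacial discrimination may be insufficient with a small acyclic diene, the sense of induction may be the opposite of the one assumed, and some 1,3 ("meta") adduct may form. The fallback sets out from 3 and 4 and comes back at 6. It replaces asymmetric catalysis by resolution. Thermal cycloaddition (PhMe, 80 °C, sealed) would give racemic 1-formyl-4-methylcyclohex-3-en-1-yl benzoate F7. Pinnick oxidation as in step 4 would give racemic 1-(benzoyloxy)-4-methylcyclohex-3-ene-1-carboxylic acid F8. Crystallisation with one enantiomer of 1-phenylethanamine would give the salt 1-phenylethanaminium (R)-1-(benzoyloxy)-4-methylcyclohex-3-ene-1-carboxylate F9, from which acidification frees 6. The enantiomer of the amine is chosen so that the salt of the (R)-acid is the less soluble one.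

Step 7. Water may be lost from the chlorosulfite towards C3 or the methyl group instead of substitution. The ester carbonyl may also capture the bromonium ion, which would return lactone 7. The fallback sets out from 6 and comes back at 9; it avoids the alcohol altogether. Esterification of 6 with (trimethylsilyl)diazomethane would give methyl (R)-1-(benzoyloxy)-4-methylcyclohex-3-ene-1-carboxylate F10. Direct bromochlorination (NBS, LiCl, MeCN, 0 °C) would then deliver chloride to the tertiary carbon. Face control by the C1 substituents alone is expected to be weaker, so 9 would have to be separated from the diastereomer that arises from the bromonium ion on the other face.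

## Further compounds

F1 | step 8 | (R)-1-hydroxy-4-methylcyclohex-3-ene-1-carboxylic acid | OC(=O)[C@@]1(O)CCC(C)=CC1
F2 | step 8 | methyl (R)-1-hydroxy-4-methylcyclohex-3-ene-1-carboxylate | COC(=O)[C@@]1(O)CCC(C)=CC1
F3 | step 8 | methyl (1R,3S,4S)-3-chloro-4-methyl-7-oxabicyclo[2.2.1]heptane-1-carboxylate | COC(=O)[C@@]1(O2)CC[C@@]2(C)[C@@H](Cl)C1
F4 | step 8 | methyl (1R,3S,4S)-4-bromo-3-chloro-1-hydroxy-4-methylcyclohexane-1-carboxylate | COC(=O)[C@@]1(O)CC[C@](C)(Br)[C@@H](Cl)C1
F5 | step 10 | (1R,3S,4S)-4-bromo-3-chloro-4-methyl-1-{(4S)-6-methyl-4-[(trimethylsilyl)oxy]hepta-1,5-dien-2-yl}cyclohexan-1-ol | C=C(C[C@H](O[Si](C)(C)C)C=C(C)C)[C@@]1(O)CC[C@](C)(Br)[C@@H](Cl)C1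
F6 | step 11 | (1R,3S,4S)-4-bromo-3-chloro-1-[(4R)-4-hydroxy-6-methylhepta-1,5-dien-2-yl]-4-methylcyclohexan-1-ol | C=C(C[C@@H](O)C=C(C)C)[C@@]1(O)CC[C@](C)(Br)[C@@H](Cl)C1
F7 | step 3 | racemic 1-formyl-4-methylcyclohex-3-en-1-yl benzoate | O=CC1(OC(=O)c2ccccc2)CCC(C)=CC1
F8 | step 3 | racemic 1-(benzoyloxy)-4-methylcyclohex-3-ene-1-carboxylic acid | OC(=O)C1(OC(=O)c2ccccc2)CCC(C)=CC1
F9 | step 3 | 1-phenylethanaminium (R)-1-(benzoyloxy)-4-methylcyclohex-3-ene-1-carboxylate (hand of the amine not drawn) | CC([NH3+])c1ccccc1.[O-]C(=O)[C@@]1(OC(=O)c2ccccc2)CCC(C)=CC1
F10 | step 7 | methyl (R)-1-(benzoyloxy)-4-methylcyclohex-3-ene-1-carboxylate | COC(=O)[C@@]1(OC(=O)c2ccccc2)CCC(C)=CC1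
A1 | alternative 1 | methyl propiolate | C#CC(=O)OC
A2 | alternative 1 | (4-methylcyclohexa-1,4-dien-1-yl)methanol | OCC1=CCC(C)=CC1
A3 | alternative 1 | [(1R,6R)-4-methyl-7-oxabicyclo[4.1.0]hept-3-en-1-yl]methanol | OC[C@@]1(O2)[C@H]2CC(C)=CC1
A4 | alternative 1 | (R)-1-(hydroxymethyl)-4-methylcyclohex-3-en-1-ol | OC[C@@]1(O)CCC(C)=CC1
A5 | alternative 2 | (R)-1-formyl-4-methylcyclohex-3-en-1-yl benzoate | O=C[C@@]1(OC(=O)c2ccccc2)CCC(C)=CC1
A6 | alternative 3 | methyl (R)-1-hydroxy-4-methylcyclohex-3-ene-1-carboxylate | COC(=O)[C@@]1(O)CCC(C)=CC1
A7 | alternative 3 | methyl (1R,3S,4S)-3-chloro-4-methyl-7-oxabicyclo[2.2.1]heptane-1-carboxylate | COC(=O)[C@@]1(O2)CC[C@@]2(C)[C@@H](Cl)C1
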